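**Retrosynthetic overview**

1. Feature: C8, the carbinol carbon that carries the methacrylate, is bonded directly to C7, the β-carbon of the butenolide ring (O–C6–C7=C11–C12=O). Its other neighbour is the C9 methylene next to the quaternary, oxygenated C10, so the C8 aldehyde is enolisable at C9 and has a β-leaving group at C10; it needs a non-basic, aldehyde-selective alkenyl metal at C7.
2. C7–C8: intramolecular Ni/Cr (Nozaki–Hiyama–Kishi) addition of a 4-iodobutenolide to the C8 aldehyde closes the ten-membered carbocycle (second ring) and sets C8.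
3. Butenolide (first ring): C6–O and C7–I by iodolactonisation of an axially chiral 2,3-allenoate; C11–C12 by Pd/CO on a propargylic carbonate; C6–C7 by asymmetric alkynylation of a C2–C6 enal.
4. C1–C2: Weinreb ketone synthesis joining a (S)-lactic acid-derived C8–C10–C1 amide (C10 by Seebach allylation, C8 fixed early as an acetal) to a C2–C6 alkyllithium whose E-C4=C5 bond comes from carboalumination.
5. Epoxide (third ring) last, by peracid on the outer face of the 4E-alkene, after the C8 methacrylate and the C10/C13 acetates are in place.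

Key step: step 18

Remark: germacrane numbering is used throughout (C1 ketone, C4=C5, C6 lactone carbinol, C7=C11 butenolide alkene, C8 ester carbinol, C10 tertiary carbinol, C12 lactone carbonyl, C13 oxymethyl). C13 is carried as a TBS ether, because a C13 acetate would be a second ionisable ester in steps 15 and 18, and is acetylated together with C10–OH in step 21. The ProPhenol antipode in step 13 is the one that attacks the Re face of the enal.

**Route**

Step 1
Reactants: 1 (S)-lactic acid
Product: 2 (2S,5S)-2-tert-butyl-5-methyl-1,3-dioxolan-4-one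
Conditions: pivalaldehyde, TsOH (cat.), H2SO4 (cat.), pentane, reflux, Dean–Stark; crystallisation of the cis acetal
Reagents that add atoms: pivalaldehyde, CC(C)(C)C=O
Why: Acid-catalysed acetalisation (Seebach self-regeneration of stereocentres) under thermodynamic control should favour the cis acetal, which is purified by crystallisation, so that the new acetal centre C2 (S) is set by the lactate centre and stores its chirality.

Step 2
Reactants: 2 (2S,5S)-2-tert-butyl-5-methyl-1,3-dioxolan-4-one; 3 allyl bromide
Product: 5 (2S,5R)-5-allyl-2-tert-butyl-5-methyl-1,3-dioxolan-4-one, via lithium enolate 4 (not isolated)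
Conditions: LDA (commercial solution), THF, −78 °C; then 3, −78 → −30 °C
Reagents that add atoms: none
Why: Enolate alkylation of the Seebach dioxolanone: the planar lithium enolate 4 is alkylated on the face trans to the tert-butyl group, so allyl takes the place of the former hydrogen and the quaternary centre (the later C10) is set as 5R by the acetal centre.

Step 3
Reactants: 5 (2S,5R)-5-allyl-2-tert-butyl-5-methyl-1,3-dioxolan-4-one
Product: 6 (R)-2-hydroxy-N-methoxy-N,2-dimethylpent-4-enamide
Conditions: MeNH(OMe)·HCl, iPrMgCl, THF, −20 → 0 °C; aq. NH4Cl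
Reagents that add atoms: N,O-dimethylhydroxylamine hydrochloride, CNOC.Cl
Why: Aminolysis of the acylal-type lactone by the chloromagnesium amide of N,O-dimethylhydroxylamine (Weinreb amide formation) opens the ring at the carbonyl, the hemiacetal alkoxide then collapses with loss of pivalaldehyde, and the quaternary centre is not touched.

Step 4
Reactants: 6 (R)-2-hydroxy-N-methoxy-N,2-dimethylpent-4-enamide
Product: 7 (R)-N-methoxy-N,2-dimethyl-2-(triethylsilyloxy)pent-4-enamide
Conditions: TESOTf, 2,6-lutidine, CH2Cl2, 0 °C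
Reagents that add atoms: triethylsilyl trifluoromethanesulfonate, CC[Si](CC)(CC)OS(=O)(=O)C(F)(F)F
Why: Silyl triflate silylation of a hindered tertiary alcohol with a pyridine base is standard and gives the TES ether that masks C10–OH up to the end.

Step 5
Reactants: 7 (R)-N-methoxy-N,2-dimethyl-2-(triethylsilyloxy)pent-4-enamide
Product: 9 (R)-N,4,4-trimethoxy-N,2-dimethyl-2-(triethylsilyloxy)butanamide, via aldehyde 8 (not isolated)
Conditions: O3, CH2Cl2, −78 °C; PPh3, −78 °C → rt; then HC(OMe)3, MeOH, PPTS (cat.), rt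
Reagents that add atoms: trimethyl orthoformate, COC(OC)OC
Why: Ozonolysis with reductive work-up followed by acid-catalysed acetalisation fixes C8 at the aldehyde oxidation level while the allyl group is the only alkene, so that no alkene has to be cleaved later beside the trisubstituted C4=C5 bond, and PPTS is too weak to remove the tertiary TES ether.

Step 6
Reactants: 10 tert-butyl(but-3-yn-1-yloxy)dimethylsilane
Product: 12 (E)-5-(tert-butyldimethylsilyloxy)-3-methylpent-2-en-1-ol, via alkenylalane 11 (not isolated)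
Conditions: Me3Al, Cp2ZrCl2 (0.2 equiv), CH2Cl2, 0 °C → rt; then n-BuLi, THF/hexane, −78 °C; (CH2O)n, → rt; aq. Rochelle salt
Reagents that add atoms: trimethylaluminium, C[Al](C)C; formaldehyde (from paraformaldehyde), C=O
Why: Zirconium-catalysed carboalumination (Negishi) adds methyl and aluminium syn across the terminal alkyne with methyl on the internal carbon, and after activation with n-BuLi the alkenyl–aluminium bond is hydroxymethylated with retention, which should give the E-trisubstituted alkene (the later C4=C5) as a single isomer.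

Step 7
Reactants: 12 (E)-5-(tert-butyldimethylsilyloxy)-3-methylpent-2-en-1-ol
Product: 13 (E)-tert-butyl{[5-(4-methoxybenzyloxy)-3-methylpent-3-en-1-yl]oxy}dimethylsilane
Conditions: NaH, PMBCl, Bu4NI (cat.), THF/DMF, 0 °C → rt
Reagents that add atoms: 4-methoxybenzyl chloride, COc1ccc(CCl)cc1
Why: Williamson etherification of the primary allylic alkoxide gives a PMB ether that tolerates the organolithium chemistry of step 10 and is later removed oxidatively.

Step 8
Reactants: 13 (E)-tert-butyl{[5-(4-methoxybenzyloxy)-3-methylpent-3-en-1-yl]oxy}dimethylsilane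
Product: 14 (E)-5-(4-methoxybenzyloxy)-3-methylpent-3-en-1-ol
Conditions: TBAF, THF, 0 °C → rt
Reagents that add atoms: none
Why: Fluoride-mediated cleavage of the primary TBS ether (desilylation) leaves the PMB ether and the alkene untouched.

Step 9
Reactants: 14 (E)-5-(4-methoxybenzyloxy)-3-methylpent-3-en-1-ol
Product: 15 (E)-1-{[(5-iodo-3-methylpent-2-en-1-yl)oxy]methyl}-4-methoxybenzene
Conditions: I2, PPh3, imidazole, CH2Cl2, 0 °C
Reagents that add atoms: iodine, II
Why: Appel-type iodination converts the primary homoallylic alcohol into the iodide by SN2 displacement of the oxyphosphonium group without touching the allylic ether.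

Step 10
Reactants: 15 (E)-1-{[(5-iodo-3-methylpent-2-en-1-yl)oxy]methyl}-4-methoxybenzene; 9 (R)-N,4,4-trimethoxy-N,2-dimethyl-2-(triethylsilyloxy)butanamide
Product: 17 (3R,7E)-1,1-dimethoxy-9-(4-methoxybenzyloxy)-3,7-dimethyl-3-(triethylsilyloxy)non-7-en-4-one, via alkyllithium 16 (not isolated)
Conditions: 15, t-BuLi (2.1 equiv), Et2O, −78 °C; then 9, −78 → −20 °C; aq. NH4Cl
Reagents that add atoms: none
Why: Lithium–iodine exchange gives the primary alkyllithium 16, whose addition to the Weinreb amide stops after one addition because the metal-chelated adduct does not collapse until work-up (Weinreb ketone synthesis), so the C1 ketone and the C1–C2 bond form without over-addition and without loss of the acetal or silyl ether.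

Step 11
Reactants: 17 (3R,7E)-1,1-dimethoxy-9-(4-methoxybenzyloxy)-3,7-dimethyl-3-(triethylsilyloxy)non-7-en-4-one
Product: 18 (3R,7E)-9-hydroxy-1,1-dimethoxy-3,7-dimethyl-3-(triethylsilyloxy)non-7-en-4-one
Conditions: DDQ, CH2Cl2/pH 7 buffer, 0 °C
Reagents that add atoms: none
Why: DDQ oxidises the electron-rich PMB ether to an oxocarbenium ion that is hydrolysed (oxidative PMB cleavage), which frees the allylic alcohol under neutral conditions that spare the TES ether, the acetal and the ketone.

Step 12
Reactants: 18 (3R,7E)-9-hydroxy-1,1-dimethoxy-3,7-dimethyl-3-(triethylsilyloxy)non-7-en-4-one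
Product: 19 (2E,7R)-9,9-dimethoxy-3,7-dimethyl-6-oxo-7-(triethylsilyloxy)non-2-enal
Conditions: activated MnO2, CH2Cl2, rt
Reagents that add atoms: none
Why: Manganese dioxide oxidises the allylic alcohol selectively to the enal (heterogeneous allylic oxidation) without E/Z isomerisation of the C4=C5 bond.

Step 13
Reactants: 19 (2E,7R)-9,9-dimethoxy-3,7-dimethyl-6-oxo-7-(triethylsilyloxy)non-2-enal; 20 tert-butyldimethyl(prop-2-yn-1-yloxy)silane
Product: 22 (3R,7E,9S)-12-(tert-butyldimethylsilyloxy)-9-hydroxy-1,1-dimethoxy-3,7-dimethyl-3-(triethylsilyloxy)dodec-7-en-10-yn-4-one, via methylzinc acetylide 21 (not isolated)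
Conditions: 20 (3 equiv), Me2Zn (3 equiv), ProPhenol (20 mol %, Re-face antipode), Ph3P=O (40 mol %), toluene, 0 °C; aq. NH4Cl
Reagents that add atoms: none
Why: Zinc–ProPhenol asymmetric alkynylation: the alkynylzinc 21 adds to the aldehyde (not to the hindered ketone) within the chiral dinuclear zinc complex, which delivers the alkyne to the Re face and sets C6 as S by reagent control, the carbinol epimer needed because steps 15 and 16 together invert C6.

Step 14
Reactants: 22 (3R,7E,9S)-12-(tert-butyldimethylsilyloxy)-9-hydroxy-1,1-dimethoxy-3,7-dimethyl-3-(triethylsilyloxy)dodec-7-en-10-yn-4-one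
Product: 23 (3R,7E,9S)-12-(tert-butyldimethylsilyloxy)-1,1-dimethoxy-3,7-dimethyl-4-oxo-3-(triethylsilyloxy)dodec-7-en-10-yn-9-yl methyl carbonate
Conditions: ClCO2Me, pyridine, DMAP (cat.), CH2Cl2, 0 °C
Reagents that add atoms: methyl chloroformate, COC(=O)Cl
Why: Acylation of the secondary alcohol with a chloroformate gives the carbonate, a leaving group mild enough to be isolated at a carbinol that is both allylic and propargylic.

Step 15
Reactants: 23 (3R,7E,9S)-12-(tert-butyldimethylsilyloxy)-1,1-dimethoxy-3,7-dimethyl-4-oxo-3-(triethylsilyloxy)dodec-7-en-10-yn-9-yl methyl carbonate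
Product: 24 methyl (aR,5E,10R)-2-[(tert-butyldimethylsilyloxy)methyl]-12,12-dimethoxy-6,10-dimethyl-9-oxo-10-(triethylsilyloxy)dodeca-2,3,5-trienoate
Conditions: Pd2(dba)3·CHCl3 (2.5 mol %), PPh3 (10 mol %), CO (1 atm), MeOH/THF, rt; product kept at or below rt
Reagents that add atoms: carbon monoxide, [C-]#[O+]
Why: Palladium(0)-catalysed alkoxycarbonylation of a propargylic carbonate (Tsuji type): Pd(0) on the alkyne displaces the carbonate in an anti SN2′ sense to give a σ-allenylpalladium at C11, CO inserts with retention and the released methoxide (or solvent methanol) forms the ester, so the C6 centre is relayed into the (aR) allene axis, while the C13 silyl ether cannot ionise and the trisubstituted alkene is a poorer ligand for Pd(0) than the alkyne.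

Step 16
Reactants: 24 methyl (aR,5E,10R)-2-[(tert-butyldimethylsilyloxy)methyl]-12,12-dimethoxy-6,10-dimethyl-9-oxo-10-(triethylsilyloxy)dodeca-2,3,5-trienoate
Product: 25 (5R)-3-[(tert-butyldimethylsilyloxy)methyl]-4-iodo-5-[(1E,6R)-8,8-dimethoxy-2,6-dimethyl-5-oxo-6-(triethylsilyloxy)oct-1-en-1-yl]furan-2(5H)-one
Conditions: I2 (2 equiv), NaHCO3, MeCN/H2O (15:1), 0 °C → rt; aq. Na2S2O3
Reagents that add atoms: iodine, II; water, O
Why: Iodolactonisation of a 2,3-allenoate: iodine activates the C6=C7 bond from the face away from the ester, the ester carbonyl oxygen attacks C6 from its own side (anti addition) and the methoxy group is lost by hydrolysis, so the allene axis is relayed to C6 (R as the iodide, the spatial arrangement of the target) and C7 receives the iodine.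

Step 17
Reactants: 25 (5R)-3-[(tert-butyldimethylsilyloxy)methyl]-4-iodo-5-[(1E,6R)-8,8-dimethoxy-2,6-dimethyl-5-oxo-6-(triethylsilyloxy)oct-1-en-1-yl]furan-2(5H)-one
Product: 26 (3R,7E)-8-[(2R)-4-[(tert-butyldimethylsilyloxy)methyl]-3-iodo-5-oxo-2,5-dihydrofuran-2-yl]-3,7-dimethyl-4-oxo-3-(triethylsilyloxy)oct-7-enal
Conditions: PPTS (cat.), acetone/H2O (10:1), 40 °C
Reagents that add atoms: water, O
Why: Mild acid-catalysed hydrolysis of the dimethyl acetal frees the C8 aldehyde, while the tertiary TES ether, the primary TBS ether and the iodobutenolide are not cleaved by PPTS in wet acetone.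

Step 18
Reactants: 26 (3R,7E)-8-[(2R)-4-[(tert-butyldimethylsilyloxy)methyl]-3-iodo-5-oxo-2,5-dihydrofuran-2-yl]-3,7-dimethyl-4-oxo-3-(triethylsilyloxy)oct-7-enal
Product: 28 (4E,6R,8S,10R)-13-(tert-butyldimethylsilyloxy)-8-hydroxy-1-oxo-10-(triethylsilyloxy)germacra-4,7(11)-dien-12,6-olide, via alkenylchromium 27 (not isolated)
Conditions: CrCl2 (8 equiv), NiCl2 (2 mol % of Cr), degassed DMF/THF, rt, slow addition of 26 to 2 mM final concentration; aqueous work-up
Reagents that add atoms: none
Why: Nickel(0), formed from NiCl2 by CrCl2, should insert into the C7–I bond of the iodobutenolide and hand the alkenyl group to chromium(III), and the alkenylchromium 27 then adds to the C8 aldehyde (Nozaki–Hiyama–Kishi reaction). The closest known reaction type is the NHK macrocyclisation of alkenyl iodides onto aldehydes, which gives medium and large ring allylic alcohols. The ten-membered carbocycle (C1–C10) closes in a 10-exo-trig mode at the aldehyde carbon, with C7–C8 as the only new skeletal bond. C8 is the only new stereocentre and is set by substrate control in the cyclic transition state, where the planar butenolide, the E-C4=C5 bond and the existing C6 and C10 centres decide which aldehyde face meets C7; the 8S alcohol is the one carried on. The step needs selectivity for the aldehyde over the C1 ketone, the lactone and the silyl ethers, and it must not enolise C9 or expel the β-silyloxy group at C10; the aldehyde preference and low basicity of organochromium(III) reagents secure both. It also needs ring closure to outrun intermolecular coupling, which slow addition at high dilution and the restricted chain (sp2 C7, E-alkene, quaternary C10) should secure.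

Step 19
Reactants: 28 (4E,6R,8S,10R)-13-(tert-butyldimethylsilyloxy)-8-hydroxy-1-oxo-10-(triethylsilyloxy)germacra-4,7(11)-dien-12,6-olide
Product: 29 (4E,6R,8S,10R)-13-(tert-butyldimethylsilyloxy)-8-(methacryloyloxy)-1-oxo-10-(triethylsilyloxy)germacra-4,7(11)-dien-12,6-olide
Conditions: methacrylic anhydride, Et3N, DMAP (cat.), CH2Cl2, 0 °C, on the crude alcohol
Reagents that add atoms: methacrylic anhydride, C=C(C)C(=O)OC(=O)C(C)=C
Why: DMAP-catalysed acylation of the secondary C8 alcohol at low temperature, run at once to forestall lactone migration from O6 to O8 and drawing on the open hydroxy ketone form of any C8–O/C1 hemiketal, gives the ester with retention at C8.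

Step 20
Reactants: 29 (4E,6R,8S,10R)-13-(tert-butyldimethylsilyloxy)-8-(methacryloyloxy)-1-oxo-10-(triethylsilyloxy)germacra-4,7(11)-dien-12,6-olide
Product: 30 (4E,6R,8S,10R)-10,13-dihydroxy-8-(methacryloyloxy)-1-oxogermacra-4,7(11)-dien-12,6-olide
Conditions: HF·pyridine, pyridine, THF, 0 °C → rt
Reagents that add atoms: none
Why: Fluoride desilylation with buffered HF·pyridine cleaves the tertiary TES ether and the primary TBS ether under non-nucleophilic conditions that spare the esters and the butenolide.

Step 21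
Reactants: 30 (4E,6R,8S,10R)-10,13-dihydroxy-8-(methacryloyloxy)-1-oxogermacra-4,7(11)-dien-12,6-olide
Product: 31 (4E,6R,8S,10R)-10,13-diacetoxy-8-(methacryloyloxy)-1-oxogermacra-4,7(11)-dien-12,6-olide
Conditions: Ac2O, Sc(OTf)3 (cat.), MeCN, −20 → 0 °C
Reagents that add atoms: acetic anhydride, CC(=O)OC(C)=O
Why: Lewis acid-catalysed acetylation acylates the primary C13 alcohol at once and the hindered tertiary α-ketol C10–OH at low temperature without base, so the base-sensitive C6–H of the butenolide is not exposed.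

Step 22
Reactants: 31 (4E,6R,8S,10R)-10,13-diacetoxy-8-(methacryloyloxy)-1-oxogermacra-4,7(11)-dien-12,6-olide
Product: 32 glaucolide A, (4R,5R,6S,8S,10R)-10,13-diacetoxy-4,5-epoxy-8-(methacryloyloxy)-1-oxogermacr-7(11)-en-12,6-olide
Conditions: mCPBA, NaHCO3, CH2Cl2, 0 °C
Reagents that add atoms: m-chloroperoxybenzoic acid, O=C(OO)c1cccc(Cl)c1
Why: Prilezhaev epoxidation: the peracid should attack only the electron-rich trisubstituted C4=C5 bond (the methacrylate and butenolide alkenes are electron-poor) from the outer face of the E-alkene, the face syn to the C6–O bond and anti to C7, which sets C4 and C5 as 4R,5R by substrate control from C6 and the ring conformation.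

**Compound list**

1 | (S)-lactic acid | C[C@H](O)C(O)=O | starting material
2 | (2S,5S)-2-tert-butyl-5-methyl-1,3-dioxolan-4-one | C[C@@H]1O[C@H](C(C)(C)C)OC1=O | intermediate
3 | allyl bromide | C=CCBr | starting material
4 | lithium (S)-2-tert-butyl-5-methyl-1,3-dioxol-4-olate (enolate of 2) | CC1=C(O[Li])O[C@@H](C(C)(C)C)O1 | intermediate
5 | (2S,5R)-5-allyl-2-tert-butyl-5-methyl-1,3-dioxolan-4-one | C[C@]1(CC=C)O[C@H](C(C)(C)C)OC1=O | intermediate
6 | (R)-2-hydroxy-N-methoxy-N,2-dimethylpent-4-enamide | C=CC[C@@](C)(O)C(=O)N(C)OC | intermediate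
7 | (R)-N-methoxy-N,2-dimethyl-2-(triethylsilyloxy)pent-4-enamide | C=CC[C@@](C)(O[Si](CC)(CC)CC)C(=O)N(C)OC | intermediate
8 | (R)-N-methoxy-N,2-dimethyl-4-oxo-2-(triethylsilyloxy)butanamide | O=CC[C@@](C)(O[Si](CC)(CC)CC)C(=O)N(C)OC | intermediate
9 | (R)-N,4,4-trimethoxy-N,2-dimethyl-2-(triethylsilyloxy)butanamide | COC(OC)C[C@@](C)(O[Si](CC)(CC)CC)C(=O)N(C)OC | intermediate
10 | tert-butyl(but-3-yn-1-yloxy)dimethylsilane | C#CCCO[Si](C)(C)C(C)(C)C | starting material
11 | (E)-[4-(tert-butyldimethylsilyloxy)-2-methylbut-1-en-1-yl]dimethylaluminium | C[Al](C)/C=C(\C)CCO[Si](C)(C)C(C)(C)C | intermediate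
12 | (E)-5-(tert-butyldimethylsilyloxy)-3-methylpent-2-en-1-ol | OC/C=C(\C)CCO[Si](C)(C)C(C)(C)C | intermediate
13 | (E)-tert-butyl{[5-(4-methoxybenzyloxy)-3-methylpent-3-en-1-yl]oxy}dimethylsilane | COc1ccc(COC/C=C(\C)CCO[Si](C)(C)C(C)(C)C)cc1 | intermediate
14 | (E)-5-(4-methoxybenzyloxy)-3-methylpent-3-en-1-ol | COc1ccc(COC/C=C(\C)CCO)cc1 | intermediate
15 | (E)-1-{[(5-iodo-3-methylpent-2-en-1-yl)oxy]methyl}-4-methoxybenzene | COc1ccc(COC/C=C(\C)CCI)cc1 | intermediate
16 | (E)-[5-(4-methoxybenzyloxy)-3-methylpent-3-en-1-yl]lithium | COc1ccc(COC/C=C(\C)CC[Li])cc1 | intermediate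
17 | (3R,7E)-1,1-dimethoxy-9-(4-methoxybenzyloxy)-3,7-dimethyl-3-(triethylsilyloxy)non-7-en-4-one | COC(OC)C[C@@](C)(O[Si](CC)(CC)CC)C(=O)CC/C(C)=C/COCc1ccc(OC)cc1 | intermediate
18 | (3R,7E)-9-hydroxy-1,1-dimethoxy-3,7-dimethyl-3-(triethylsilyloxy)non-7-en-4-one | COC(OC)C[C@@](C)(O[Si](CC)(CC)CC)C(=O)CC/C(C)=C/CO | intermediate
19 | (2E,7R)-9,9-dimethoxy-3,7-dimethyl-6-oxo-7-(triethylsilyloxy)non-2-enal | COC(OC)C[C@@](C)(O[Si](CC)(CC)CC)C(=O)CC/C(C)=C/C=O | intermediate
20 | tert-butyldimethyl(prop-2-yn-1-yloxy)silane | C#CCO[Si](C)(C)C(C)(C)C | starting material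
21 | methyl[3-(tert-butyldimethylsilyloxy)prop-1-yn-1-yl]zinc | C[Zn]C#CCO[Si](C)(C)C(C)(C)C | intermediate
22 | (3R,7E,9S)-12-(tert-butyldimethylsilyloxy)-9-hydroxy-1,1-dimethoxy-3,7-dimethyl-3-(triethylsilyloxy)dodec-7-en-10-yn-4-one | COC(OC)C[C@@](C)(O[Si](CC)(CC)CC)C(=O)CC/C(C)=C/[C@H](O)C#CCO[Si](C)(C)C(C)(C)C | intermediate
23 | (3R,7E,9S)-12-(tert-butyldimethylsilyloxy)-1,1-dimethoxy-3,7-dimethyl-4-oxo-3-(triethylsilyloxy)dodec-7-en-10-yn-9-yl methyl carbonate | COC(OC)C[C@@](C)(O[Si](CC)(CC)CC)C(=O)CC/C(C)=C/[C@H](OC(=O)OC)C#CCO[Si](C)(C)C(C)(C)C | intermediate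
24 | methyl (aR,5E,10R)-2-[(tert-butyldimethylsilyloxy)methyl]-12,12-dimethoxy-6,10-dimethyl-9-oxo-10-(triethylsilyloxy)dodeca-2,3,5-trienoate | COC(OC)C[C@@](C)(O[Si](CC)(CC)CC)C(=O)CC/C(C)=C/C([H])=[C@@]=C(C(=O)OC)CO[Si](C)(C)C(C)(C)C | intermediate
25 | (5R)-3-[(tert-butyldimethylsilyloxy)methyl]-4-iodo-5-[(1E,6R)-8,8-dimethoxy-2,6-dimethyl-5-oxo-6-(triethylsilyloxy)oct-1-en-1-yl]furan-2(5H)-one | COC(OC)C[C@@](C)(O[Si](CC)(CC)CC)C(=O)CC/C(C)=C/[C@H]1OC(=O)C(CO[Si](C)(C)C(C)(C)C)=C1I | intermediate
26 | (3R,7E)-8-[(2R)-4-[(tert-butyldimethylsilyloxy)methyl]-3-iodo-5-oxo-2,5-dihydrofuran-2-yl]-3,7-dimethyl-4-oxo-3-(triethylsilyloxy)oct-7-enal | O=CC[C@@](C)(O[Si](CC)(CC)CC)C(=O)CC/C(C)=C/[C@H]1OC(=O)C(CO[Si](C)(C)C(C)(C)C)=C1I | intermediate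
27 | alkenylchromium(III) dichloride of 26 (CrCl2 on C7 in place of iodine) | O=CC[C@@](C)(O[Si](CC)(CC)CC)C(=O)CC/C(C)=C/[C@H]1OC(=O)C(CO[Si](C)(C)C(C)(C)C)=C1[Cr](Cl)Cl | intermediate
28 | (4E,6R,8S,10R)-13-(tert-butyldimethylsilyloxy)-8-hydroxy-1-oxo-10-(triethylsilyloxy)germacra-4,7(11)-dien-12,6-olide | O[C@H]1C[C@@](C)(O[Si](CC)(CC)CC)C(=O)CC/C(C)=C/[C@H]2OC(=O)C(CO[Si](C)(C)C(C)(C)C)=C12 | intermediate
29 | (4E,6R,8S,10R)-13-(tert-butyldimethylsilyloxy)-8-(methacryloyloxy)-1-oxo-10-(triethylsilyloxy)germacra-4,7(11)-dien-12,6-olide | C=C(C)C(=O)O[C@H]1C[C@@](C)(O[Si](CC)(CC)CC)C(=O)CC/C(C)=C/[C@H]2OC(=O)C(CO[Si](C)(C)C(C)(C)C)=C12 | intermediate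
30 | (4E,6R,8S,10R)-10,13-dihydroxy-8-(methacryloyloxy)-1-oxogermacra-4,7(11)-dien-12,6-olide | C=C(C)C(=O)O[C@H]1C[C@@](C)(O)C(=O)CC/C(C)=C/[C@H]2OC(=O)C(CO)=C12 | intermediate
31 | (4E,6R,8S,10R)-10,13-diacetoxy-8-(methacryloyloxy)-1-oxogermacra-4,7(11)-dien-12,6-olide | C=C(C)C(=O)O[C@H]1C[C@@](C)(OC(C)=O)C(=O)CC/C(C)=C/[C@H]2OC(=O)C(COC(C)=O)=C12 | intermediate
32 | glaucolide A | C=C(C)C(=O)O[C@H]1C[C@@](C)(OC(C)=O)C(=O)CC[C@@]2(C)O[C@@H]2[C@H]2OC(=O)C(COC(C)=O)=C12 | target

**Step count and risks**

Total steps: 22. Longest linear sequence: 18 steps (steps 1–5 and 10–22); the C2–C6 side chain takes steps 6–9.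

Steps most likely to fail:

1. Step 18 (ring closure). The aldehyde may be attacked from the wrong face in the cyclic transition state (poor facial selectivity at C8), and intermolecular coupling or reduction of the C–I bond may compete with closure; the latter is met by dilution and slow addition. For the stereochemical failure the fallback sets out from 26 and rejoins the route at 29. The cyclisation is run as before, and the 8R alcohol, (4E,6R,8R,10R)-13-(tert-butyldimethylsilyloxy)-8-hydroxy-1-oxo-10-(triethylsilyloxy)germacra-4,7(11)-dien-12,6-olide F1, is isolated. It is esterified with inversion in a Mitsunobu reaction (PPh3, DIAD, methacrylic acid, toluene, 0 °C), so that C8 is set by SN2 displacement at the carbinol and not by the ring closure, and step 19 is skipped.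

2. Step 15 (carbonylation). Ionisation at a carbinol that is both allylic and propargylic may let the palladium intermediate equilibrate through the allyl manifold, which would erode the transfer of chirality from C6 to the allene axis and hence the configuration of C6 in 25; a thermal [1,5]-hydrogen shift of the vinylallene is a second drain if 24 is warmed. The fallback gives up the relay from C6 and sets the axis by the catalyst; it sets out from 19 and rejoins the route at 24. Enal 19 is alkynylated with 20 without a chiral ligand (Me2Zn, toluene), which gives 22 together with its C6 epimer, (3R,7E,9R)-12-(tert-butyldimethylsilyloxy)-9-hydroxy-1,1-dimethoxy-3,7-dimethyl-3-(triethylsilyloxy)dodec-7-en-10-yn-4-one F2. The mixture is converted as in step 14 into 23 and the epimeric (9R)-methyl carbonate F3. Both carbonates are then carbonylated in an enantioconvergent way with a palladium catalyst that carries a chiral biaryl bisphosphine (CO, MeOH, rt), where the interconverting allenyl- and propargyl-palladium species are funnelled to the (aR) axis by the ligand.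

3. Step 22 (epoxidation). The peracid may approach the other face of the C4=C5 bond if the ten-membered ring does not adopt the expected conformation (poor facial selectivity). The fallback sets out from 31 and rejoins the route at 32, and delivers the oxygen to the face the peracid does not reach. NBS in aqueous DME at 0 °C forms the bromonium ion on the accessible face, and water opens it at the tertiary C4 from the opposite face to give the bromohydrin (4R,5S,6S,8S,10R)-10,13-diacetoxy-5-bromo-4-hydroxy-8-(methacryloyloxy)-1-oxogermacr-7(11)-en-12,6-olide F4. Ag2O in DME then closes the epoxide by intramolecular SN2 displacement at C5, without base strong enough to touch the esters.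

Further compounds
F1 | step 18 | (4E,6R,8R,10R)-13-(tert-butyldimethylsilyloxy)-8-hydroxy-1-oxo-10-(triethylsilyloxy)germacra-4,7(11)-dien-12,6-olide | O[C@@H]1C[C@@](C)(O[Si](CC)(CC)CC)C(=O)CC/C(C)=C/[C@H]2OC(=O)C(CO[Si](C)(C)C(C)(C)C)=C12
F2 | step 15 | (3R,7E,9R)-12-(tert-butyldimethylsilyloxy)-9-hydroxy-1,1-dimethoxy-3,7-dimethyl-3-(triethylsilyloxy)dodec-7-en-10-yn-4-one | COC(OC)C[C@@](C)(O[Si](CC)(CC)CC)C(=O)CC/C(C)=C/[C@@H](O)C#CCO[Si](C)(C)C(C)(C)C
F3 | step 15 | (3R,7E,9R)-12-(tert-butyldimethylsilyloxy)-1,1-dimethoxy-3,7-dimethyl-4-oxo-3-(triethylsilyloxy)dodec-7-en-10-yn-9-yl methyl carbonate | COC(OC)C[C@@](C)(O[Si](CC)(CC)CC)C(=O)CC/C(C)=C/[C@@H](OC(=O)OC)C#CCO[Si](C)(C)C(C)(C)C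
F4 | step 22 | (4R,5S,6S,8S,10R)-10,13-diacetoxy-5-bromo-4-hydroxy-8-(methacryloyloxy)-1-oxogermacr-7(11)-en-12,6-olide | C=C(C)C(=O)O[C@H]1C[C@@](C)(OC(C)=O)C(=O)CC[C@@](C)(O)[C@@H](Br)[C@H]2OC(=O)C(COC(C)=O)=C12
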